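The route rests on the C6–C7 bond, which belongs to both the ten-membered carbocycle (C1–C10) and the butenolide (O, C6, C7, C11, C12); C6 is at once the allylic carbinol carbon and the lactone alkoxy carbon. A nickel-catalysed, chromium-mediated addition joins the C7 enol-triflate carbon to the C6 aldehyde of an open-chain precursor, and the C6 alkoxide, held cis to the C12 ester across C7=C11, lactonises at once: one operation gives carbocycle, lactone and the C6 stereocentre. The precursor is an acyclic (Z)-β-triflyloxy acrylate carrying the C13 silyl ether, the (1R,10R)-epoxide, the (3S)-acetate and an (E)-enal, built from (R)-linalool, (E)-4-acetoxy-2-methylbut-2-enal and methyl 3-hydroxypropanoate.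

Key step: step 13

Remark: atoms are numbered as in germacranolides (ring C1–C10, lactone carbons C11–C13, C14 on C10, C15 on C4). Compounds 18–20 are carried as mixtures of C7/C11 diastereomers because both centres become sp2 by step 12.

Step 1
Reactants: 1 (R)-linalool [(3R)-3,7-dimethylocta-1,6-dien-3-ol]
Product: 2 (3R)-3,7-dimethyl-3-(triethylsilyloxy)octa-1,6-diene
Conditions: TESOTf, 2,6-lutidine, CH2Cl2, −78 to 0 °C
Reagents that add atoms: triethylsilyl trifluoromethanesulfonate, CC[Si](CC)(CC)OS(=O)(=O)C(F)(F)F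
Why: Silyl triflate with a hindered pyridine base silylates even a tertiary allylic alcohol (silyl ether formation), the C10 stereocentre is not involved, and the ether keeps the hydroxyl from attacking palladium-activated alkenes in step 2 and from binding boron in step 3.

Step 2
Reactants: 2 (3R)-3,7-dimethyl-3-(triethylsilyloxy)octa-1,6-diene
Product: 3 (3R)-3,7-dimethyl-3-(triethylsilyloxy)oct-6-en-2-one
Conditions: Pd(quinox)Cl2 (cat.; quinox = 2-(4,5-dihydrooxazol-2-yl)quinoline), AgSbF6 (cat.), aq. t-BuOOH, CH2Cl2, 0 °C to rt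
Reagents that add atoms: tert-butyl hydroperoxide, CC(C)(C)OO
Why: A peroxide-driven Wacker oxidation should convert only the monosubstituted vinyl group and leave the trisubstituted alkene, and with an allylic oxygen substituent this cationic palladium system favours the methyl ketone over the aldehyde; the fully substituted C10 cannot epimerise.

Step 3
Reactants: 3 (3R)-3,7-dimethyl-3-(triethylsilyloxy)oct-6-en-2-one; 4 (E)-4-acetoxy-2-methylbut-2-enal
Product: 7 (2E,4S,7R)-4-hydroxy-3,7,11-trimethyl-6-oxo-7-(triethylsilyloxy)dodeca-2,10-dien-1-yl acetate, via enol borinate 5 (not isolated), via boron aldolate 6 (not isolated)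
Conditions: (+)-Ipc2BCl, Et3N, Et2O, 0 °C; 4, −78 to −20 °C; then H2O2, MeOH, pH 7 buffer, 0 °C
Reagents that add atoms: none
Why: Boron aldol addition of a methyl ketone that can enolise only at C2: the diisopinocampheylboron enolate 5 derived from (+)-Ipc2BCl is expected to attack the Si face of the aldehyde of 4 (reagent control), which sets C3 as S, and the 1,2-addition leaves the E alkene and the primary acetate untouched.

Step 4
Reactants: 7 (2E,4S,7R)-4-hydroxy-3,7,11-trimethyl-6-oxo-7-(triethylsilyloxy)dodeca-2,10-dien-1-yl acetate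
Product: 9 (2E,4S,6S,7R)-6-hydroxy-3,7,11-trimethyl-7-(triethylsilyloxy)dodeca-2,10-diene-1,4-diyl diacetate, via hemiacetal 8 (not isolated)
Conditions: SmI2 (0.3 equiv, premixed with the aldehyde), MeCHO (excess), THF, −10 °C
Reagents that add atoms: acetaldehyde, CC=O
Why: Evans–Tishchenko reduction: the C3 hydroxyl adds to acetaldehyde and the hemiacetal 8 bound to trivalent samarium passes its hydride to the C1 ketone through a chair-like six-membered transition state, which sets C1 as S in a 1,3-anti relation to C3 and leaves the acetyl group on the C3 oxygen and the hindered C1 hydroxyl free.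

Step 5
Reactants: 9 (2E,4S,6S,7R)-6-hydroxy-3,7,11-trimethyl-7-(triethylsilyloxy)dodeca-2,10-diene-1,4-diyl diacetate
Product: 10 (2E,4S,6S,7R)-6-(methylsulfonyloxy)-3,7,11-trimethyl-7-(triethylsilyloxy)dodeca-2,10-diene-1,4-diyl diacetate
Conditions: MsCl, Et3N, CH2Cl2, 0 °C
Reagents that add atoms: methanesulfonyl chloride, CS(=O)(=O)Cl
Why: Sulfonylation through sulfene reaches even a hindered secondary alcohol, the only free hydroxyl of 9, and keeps the C1 configuration because the C–O bond is not broken.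

Step 6
Reactants: 10 (2E,4S,6S,7R)-6-(methylsulfonyloxy)-3,7,11-trimethyl-7-(triethylsilyloxy)dodeca-2,10-diene-1,4-diyl diacetate
Product: 12 (2E,4S)-3-methyl-5-[(2R,3R)-3-methyl-3-(4-methylpent-3-en-1-yl)oxiran-2-yl]pent-2-ene-1,4-diyl diacetate, via hydroxy mesylate 11 (not isolated)
Conditions: Bu4NF, THF, 0 °C to rt
Reagents that add atoms: none
Why: Fluoride cleaves the tertiary silyl ether and the C10 alkoxide of 11 displaces the neighbouring mesylate in an intramolecular Williamson etherification (3-exo-tet) with inversion at C1, which gives the trans (1R,10R)-epoxide while C10 keeps the configuration of linalool; the acetates should survive fluoride at this temperature.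

Step 7
Reactants: 12 (2E,4S)-3-methyl-5-[(2R,3R)-3-methyl-3-(4-methylpent-3-en-1-yl)oxiran-2-yl]pent-2-ene-1,4-diyl diacetate
Product: 14 (2E,4S)-3-methyl-5-[(2R,3R)-3-methyl-3-(3-oxopropyl)oxiran-2-yl]pent-2-ene-1,4-diyl diacetate, via ozonide 13 (not isolated)
Conditions: O3, CH2Cl2, −78 °C (Sudan Red 7B end point); PPh3, −78 °C to rt
Reagents that add atoms: ozone, [O-][O+]=O
Why: Ozonolysis with reductive work-up: the electron-rich isopropylidene alkene reacts first, whereas the C4=C5 alkene is deactivated by two allylic acetoxy groups, and the dye indicator marks the end point before over-oxidation; epoxide and esters are inert.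

Step 8
Reactants: 15 methyl 3-hydroxypropanoate
Product: 16 methyl 3-(tert-butyldimethylsilyloxy)propanoate
Conditions: TBSCl, imidazole, CH2Cl2, rt
Reagents that add atoms: tert-butyldimethylsilyl chloride, CC(C)(C)[Si](C)(C)Cl
Why: Standard silylation of a primary alcohol with a silyl chloride and imidazole; no stereocentre is involved.

Step 9
Reactants: 14 (2E,4S)-3-methyl-5-[(2R,3R)-3-methyl-3-(3-oxopropyl)oxiran-2-yl]pent-2-ene-1,4-diyl diacetate; 16 methyl 3-(tert-butyldimethylsilyloxy)propanoate
Product: 18 methyl 5-{(2R,3R)-3-[(2S,3E)-2,5-diacetoxy-3-methylpent-3-en-1-yl]-2-methyloxiran-2-yl}-2-[(tert-butyldimethylsilyloxy)methyl]-3-hydroxypentanoate, via lithium enolate 17 (not isolated)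
Conditions: 16, LiN(iPr)2, THF, −78 °C; then 14, −78 °C; AcOH quench at −78 °C
Reagents that add atoms: none
Why: Aldol addition of a lithium ester enolate: at −78 °C the enolate 17 adds to the aldehyde much faster than to the acetates or the epoxide and does not expel its β-silyloxy group, and the two new stereocentres (C7, C11) need no control because both become sp2 by step 12.

Step 10
Reactants: 18 methyl 5-{(2R,3R)-3-[(2S,3E)-2,5-diacetoxy-3-methylpent-3-en-1-yl]-2-methyloxiran-2-yl}-2-[(tert-butyldimethylsilyloxy)methyl]-3-hydroxypentanoate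
Product: 19 methyl 5-{(2R,3R)-3-[(2S,3E)-2-acetoxy-5-hydroxy-3-methylpent-3-en-1-yl]-2-methyloxiran-2-yl}-2-[(tert-butyldimethylsilyloxy)methyl]-3-hydroxypentanoate
Conditions: [t-Bu2Sn(OH)Cl]2 (cat.), MeOH/THF, rt
Reagents that add atoms: none
Why: Neutral tin-catalysed transesterification with methanol cleaves unhindered primary acetates much faster than secondary ones, so the C6 acetate should go and the C3 acetate stay, and the neutral medium spares the epoxide, the silyl ether and the β-hydroxy ester.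

Step 11
Reactants: 19 methyl 5-{(2R,3R)-3-[(2S,3E)-2-acetoxy-5-hydroxy-3-methylpent-3-en-1-yl]-2-methyloxiran-2-yl}-2-[(tert-butyldimethylsilyloxy)methyl]-3-hydroxypentanoate
Product: 20 methyl 5-{(2R,3R)-3-[(2S,3E)-2-acetoxy-3-methyl-5-oxopent-3-en-1-yl]-2-methyloxiran-2-yl}-2-[(tert-butyldimethylsilyloxy)methyl]-3-oxopentanoate
Conditions: Dess–Martin periodinane, NaHCO3, CH2Cl2, 0 °C to rt
Reagents that add atoms: none
Why: Dess–Martin oxidation with a hypervalent iodine reagent turns the C7 carbinol into the ketone and the allylic C6 alcohol into the enal in one operation without touching the alkene geometry, the epoxide, the acetate or the silyl ether under bicarbonate buffering.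

Step 12
Reactants: 20 methyl 5-{(2R,3R)-3-[(2S,3E)-2-acetoxy-3-methyl-5-oxopent-3-en-1-yl]-2-methyloxiran-2-yl}-2-[(tert-butyldimethylsilyloxy)methyl]-3-oxopentanoate
Product: 22 methyl (2Z)-5-{(2R,3R)-3-[(2S,3E)-2-acetoxy-3-methyl-5-oxopent-3-en-1-yl]-2-methyloxiran-2-yl}-2-[(tert-butyldimethylsilyloxy)methyl]-3-(trifluoromethylsulfonyloxy)pent-2-enoate, via sodium enolate 21 (not isolated)
Conditions: NaH (1 equiv), THF, 0 °C; PhNTf2, 0 °C to rt
Reagents that add atoms: N-phenylbis(trifluoromethanesulfonimide), O=S(=O)(N(c1ccccc1)S(=O)(=O)C(F)(F)F)C(F)(F)F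
Why: O-Sulfonylation of a β-keto ester enolate: one equivalent of NaH removes only the most acidic C11 hydrogen, sodium chelated between the enolate oxygen and the ester carbonyl holds the two oxygens cis in 21, and trapping with the mild triflimide should therefore give the Z triflate, the geometry needed for lactonisation, without harm to the enal.

Step 13
Reactants: 22 methyl (2Z)-5-{(2R,3R)-3-[(2S,3E)-2-acetoxy-3-methyl-5-oxopent-3-en-1-yl]-2-methyloxiran-2-yl}-2-[(tert-butyldimethylsilyloxy)methyl]-3-(trifluoromethylsulfonyloxy)pent-2-enoate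
Product: 26 (1R,3S,4E,6R,10R)-3-acetoxy-13-(tert-butyldimethylsilyloxy)-1,10-epoxygermacra-4,7(11)-dien-12,6-olide, via alkenylnickel triflate 23 (not isolated), via alkenylchromium dichloride 24 (not isolated), via chromium alkoxide 25 (not isolated)
Conditions: CrCl2 (15 equiv), NiCl2 (0.3 equiv), 4-tert-butylpyridine, DMF/THF, rt, 22 added by syringe pump (about 2 mM); aqueous NH4Cl work-up
Reagents that add atoms: none
Why: Divalent chromium reduces NiCl2 to zerovalent nickel, which inserts into the C7–OTf bond with retention of alkene geometry to give 23; transmetalation to trivalent chromium gives the alkenylchromium 24, which adds 1,2 to the C6 aldehyde and should leave acetate, silyl ether and, with the pyridine buffer, the epoxide untouched. The closest known reaction types are the intramolecular Nozaki–Hiyama–Kishi macrocyclisation and the Nozaki–Hiyama–Kishi butenolide synthesis from (Z)-β-triflyloxy or β-iodo acrylates and aldehydes. The ten-membered carbocycle closes by 10-exo-trig addition of C7 to the C6 carbonyl, and the butenolide closes by 5-exo-trig acyl substitution of the chromium alkoxide 25 on the C12 methyl ester, which is possible only because the Z geometry from step 12 places C6–O and C12 cis on C7=C11. The new C6 stereocentre is set under substrate control in the cyclic transition state: the E enal should react s-trans, and the rigid trans-epoxide and the C3 acetoxy group bias the fold of the tether so that the aldehyde face leading to 6R, the configuration of the crown-like germacranolide ring, is the one offered to C7. The step needs ring closure to outrun intermolecular coupling and protodemetalation, which the slow addition at high dilution and the few rotatable bonds of 22 (E enal, epoxide, tetrasubstituted alkene) are meant to secure.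

Step 14
Reactants: 26 (1R,3S,4E,6R,10R)-3-acetoxy-13-(tert-butyldimethylsilyloxy)-1,10-epoxygermacra-4,7(11)-dien-12,6-olide
Product: 27 (1R,3S,4E,6R,10R)-3-acetoxy-1,10-epoxy-13-hydroxygermacra-4,7(11)-dien-12,6-olide
Conditions: Bu4NF, AcOH, THF, 0 °C to rt
Reagents that add atoms: none
Why: Fluoride-mediated desilylation buffered with acetic acid removes the primary silyl ether while avoiding base-induced epimerisation at C6 or acetate migration and acid-induced transannular opening of the epoxide.

Step 15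
Reactants: 27 (1R,3S,4E,6R,10R)-3-acetoxy-1,10-epoxy-13-hydroxygermacra-4,7(11)-dien-12,6-olide
Product: 28 (1R,3S,4E,6R,10R)-3,13-diacetoxy-1,10-epoxygermacra-4,7(11)-dien-12,6-olide (CNP0294733.1)
Conditions: Ac2O, pyridine, DMAP (cat.), CH2Cl2, 0 °C
Reagents that add atoms: acetic anhydride, CC(=O)OC(C)=O
Why: Nucleophile-catalysed acetylation of the primary allylic alcohol; no stereocentre is affected and the mild base should not epimerise C6 at this temperature.

Compound list

1 | (R)-linalool, (3R)-3,7-dimethylocta-1,6-dien-3-ol | CC(C)=CCC[C@@](C)(O)C=C | starting material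
2 | (3R)-3,7-dimethyl-3-(triethylsilyloxy)octa-1,6-diene | CC(C)=CCC[C@@](C)(O[Si](CC)(CC)CC)C=C | intermediate
3 | (3R)-3,7-dimethyl-3-(triethylsilyloxy)oct-6-en-2-one | CC(C)=CCC[C@@](C)(O[Si](CC)(CC)CC)C(C)=O | intermediate
4 | (E)-4-acetoxy-2-methylbut-2-enal | CC(=O)OC/C=C(\C)C=O | starting material
5 | diisopinocampheylboron enolate of 3 (Ipc groups as in (+)-Ipc2BCl) | CC(C)=CCC[C@@](C)(O[Si](CC)(CC)CC)C(=C)OB([C@H]1C[C@H]2C[C@@H]([C@@H]1C)C2(C)C)[C@H]1C[C@H]2C[C@@H]([C@@H]1C)C2(C)C | intermediate (not isolated)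
6 | O-diisopinocampheylboryl aldolate of 7 | CC(C)=CCC[C@@](C)(O[Si](CC)(CC)CC)C(=O)C[C@H](OB([C@H]1C[C@H]2C[C@@H]([C@@H]1C)C2(C)C)[C@H]1C[C@H]2C[C@@H]([C@@H]1C)C2(C)C)/C(C)=C/COC(C)=O | intermediate (not isolated)
7 | (2E,4S,7R)-4-hydroxy-3,7,11-trimethyl-6-oxo-7-(triethylsilyloxy)dodeca-2,10-dien-1-yl acetate (C3 S, C10 R) | CC(C)=CCC[C@@](C)(O[Si](CC)(CC)CC)C(=O)C[C@H](O)/C(C)=C/COC(C)=O | intermediate
8 | acetaldehyde hemiacetal at the C3 oxygen of 7, bound to trivalent samarium (drawn as the free hemiacetal) | CC(C)=CCC[C@@](C)(O[Si](CC)(CC)CC)C(=O)C[C@H](OC(C)O)/C(C)=C/COC(C)=O | intermediate (not isolated)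
9 | (2E,4S,6S,7R)-6-hydroxy-3,7,11-trimethyl-7-(triethylsilyloxy)dodeca-2,10-diene-1,4-diyl diacetate (C1 S, C3 S, C10 R) | CC(C)=CCC[C@@](C)(O[Si](CC)(CC)CC)[C@@H](O)C[C@H](OC(C)=O)/C(C)=C/COC(C)=O | intermediate
10 | (2E,4S,6S,7R)-6-(methylsulfonyloxy)-3,7,11-trimethyl-7-(triethylsilyloxy)dodeca-2,10-diene-1,4-diyl diacetate | CC(C)=CCC[C@@](C)(O[Si](CC)(CC)CC)[C@@H](OS(C)(=O)=O)C[C@H](OC(C)=O)/C(C)=C/COC(C)=O | intermediate
11 | (2E,4S,6S,7R)-7-hydroxy-6-(methylsulfonyloxy)-3,7,11-trimethyldodeca-2,10-diene-1,4-diyl diacetate (reacts as its alkoxide) | CC(C)=CCC[C@@](C)(O)[C@@H](OS(C)(=O)=O)C[C@H](OC(C)=O)/C(C)=C/COC(C)=O | intermediate (not isolated)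
12 | (2E,4S)-3-methyl-5-[(2R,3R)-3-methyl-3-(4-methylpent-3-en-1-yl)oxiran-2-yl]pent-2-ene-1,4-diyl diacetate | CC(C)=CCC[C@@]1(C)O[C@@H]1C[C@H](OC(C)=O)/C(C)=C/COC(C)=O | intermediate
13 | secondary ozonide (3,3-dimethyl-1,2,4-trioxolane) of the isopropylidene alkene of 12 | CC1(C)OOC(CC[C@@]2(C)O[C@@H]2C[C@H](OC(C)=O)/C(C)=C/COC(C)=O)O1 | intermediate (not isolated)
14 | (2E,4S)-3-methyl-5-[(2R,3R)-3-methyl-3-(3-oxopropyl)oxiran-2-yl]pent-2-ene-1,4-diyl diacetate | O=CCC[C@@]1(C)O[C@@H]1C[C@H](OC(C)=O)/C(C)=C/COC(C)=O | intermediate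
15 | methyl 3-hydroxypropanoate | COC(=O)CCO | starting material
16 | methyl 3-(tert-butyldimethylsilyloxy)propanoate | COC(=O)CCO[Si](C)(C)C(C)(C)C | intermediate
17 | lithium enolate of 16 | [Li]OC(OC)=CCO[Si](C)(C)C(C)(C)C | intermediate (not isolated)
18 | methyl 5-{(2R,3R)-3-[(2S,3E)-2,5-diacetoxy-3-methylpent-3-en-1-yl]-2-methyloxiran-2-yl}-2-[(tert-butyldimethylsilyloxy)methyl]-3-hydroxypentanoate (mixture at C7 and C11) | COC(=O)C(CO[Si](C)(C)C(C)(C)C)C(O)CC[C@@]1(C)O[C@@H]1C[C@H](OC(C)=O)/C(C)=C/COC(C)=O | intermediate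
19 | methyl 5-{(2R,3R)-3-[(2S,3E)-2-acetoxy-5-hydroxy-3-methylpent-3-en-1-yl]-2-methyloxiran-2-yl}-2-[(tert-butyldimethylsilyloxy)methyl]-3-hydroxypentanoate (mixture at C7 and C11) | COC(=O)C(CO[Si](C)(C)C(C)(C)C)C(O)CC[C@@]1(C)O[C@@H]1C[C@H](OC(C)=O)/C(C)=C/CO | intermediate
20 | methyl 5-{(2R,3R)-3-[(2S,3E)-2-acetoxy-3-methyl-5-oxopent-3-en-1-yl]-2-methyloxiran-2-yl}-2-[(tert-butyldimethylsilyloxy)methyl]-3-oxopentanoate (C11 epimers) | COC(=O)C(CO[Si](C)(C)C(C)(C)C)C(=O)CC[C@@]1(C)O[C@@H]1C[C@H](OC(C)=O)/C(C)=C/C=O | intermediate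
21 | chelated sodium (Z)-enolate of 20 | COC(=O)/C(CO[Si](C)(C)C(C)(C)C)=C([O-])/CC[C@@]1(C)O[C@@H]1C[C@H](OC(C)=O)/C(C)=C/C=O.[Na+] | intermediate (not isolated)
22 | methyl (2Z)-5-{(2R,3R)-3-[(2S,3E)-2-acetoxy-3-methyl-5-oxopent-3-en-1-yl]-2-methyloxiran-2-yl}-2-[(tert-butyldimethylsilyloxy)methyl]-3-(trifluoromethylsulfonyloxy)pent-2-enoate (seco enal Z-enol triflate) | COC(=O)/C(CO[Si](C)(C)C(C)(C)C)=C(OS(=O)(=O)C(F)(F)F)/CC[C@@]1(C)O[C@@H]1C[C@H](OC(C)=O)/C(C)=C/C=O | intermediate
23 | C7 alkenylnickel triflate from 22 (divalent nickel) | COC(=O)/C(CO[Si](C)(C)C(C)(C)C)=C([Ni]OS(=O)(=O)C(F)(F)F)/CC[C@@]1(C)O[C@@H]1C[C@H](OC(C)=O)/C(C)=C/C=O | intermediate (not isolated)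
24 | C7 alkenylchromium dichloride from 22 (trivalent chromium) | COC(=O)/C(CO[Si](C)(C)C(C)(C)C)=C([Cr](Cl)Cl)/CC[C@@]1(C)O[C@@H]1C[C@H](OC(C)=O)/C(C)=C/C=O | intermediate (not isolated)
25 | ring-closed (6R)-C6 chromium alkoxide, ten-membered ring with exocyclic (Z)-C7=C11 bearing CO2Me and CH2OTBS | COC(=O)/C(CO[Si](C)(C)C(C)(C)C)=C1/CC[C@@]2(C)O[C@@H]2C[C@H](OC(C)=O)/C(C)=C/[C@H]1O[Cr](Cl)Cl | intermediate (not isolated)
26 | (1R,3S,4E,6R,10R)-3-acetoxy-13-(tert-butyldimethylsilyloxy)-1,10-epoxygermacra-4,7(11)-dien-12,6-olide | CC(C)(C)[Si](C)(C)OCC1=C2CC[C@@]3(C)O[C@@H]3C[C@H](OC(C)=O)/C(C)=C/[C@H]2OC1=O | intermediate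
27 | (1R,3S,4E,6R,10R)-3-acetoxy-1,10-epoxy-13-hydroxygermacra-4,7(11)-dien-12,6-olide | OCC1=C2CC[C@@]3(C)O[C@@H]3C[C@H](OC(C)=O)/C(C)=C/[C@H]2OC1=O | intermediate
28 | (1R,3S,4E,6R,10R)-3,13-diacetoxy-1,10-epoxygermacra-4,7(11)-dien-12,6-olide (CNP0294733.1) | CC(=O)OCC1=C2CC[C@@]3(C)O[C@@H]3C[C@H](OC(C)=O)/C(C)=C/[C@H]2OC1=O | target

Total step count: 15. Longest linear sequence: 14 steps (steps 1–7 and 9–15, from (R)-linalool).

Steps most likely to fail

Step 13. The aldehyde may be attacked on the wrong face during ring closure, so that the C6 epimer dominates, and intermolecular coupling may compete with cyclisation. The fallback sets out from 22 and returns at 26; it corrects C6 after the ring is made instead of during C–C bond formation. The cyclisation is run as in step 13, and the lactone with the wrong C6 configuration, the C6 epimer of 26 F1, is treated with TBSOTf and Et3N (CH2Cl2, −78 °C). This should remove the doubly activated C6 hydrogen and give the ring-fused 2-silyloxyfuran F2, in which C6 is planar. Cleavage of the labile furyl silyl ether with Bu4NF/AcOH at −78 °C should protonate C6 under kinetic control from the exposed outer face of the furan and return the conjugated butenolide 26. If the kinetic protonation shows the same bias, equilibration of F1 with DBU offers the thermodynamic ratio.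

Step 3. The boron reagent may fail to override the unknown 1,4-bias of the C10 centre, so that addition to both faces of the enal gives a mixture of C3 epimers.

Step 10. The C3 acetate may be partly lost or may migrate while the C6 acetate is removed. The fallback sets out from 7 and returns at 19; it gives the C6 oxygen an orthogonal protecting group before the C3 acetate exists. Methanolysis of the only acetate of 7 with the same tin catalyst should give the C3,C6-diol F3. TBSCl/imidazole should silylate the primary allylic hydroxyl selectively to give the C6 silyl ether F4. Evans–Tishchenko reduction as in step 4 gives the C3 monoacetate F5, and MsCl/Et3N gives the C1 mesylate F6. An excess of Bu4NF then removes both silyl groups and closes the epoxide, giving the epoxy alcohol F7 with only the C3 acetate left. Ozonolysis as in step 7 gives the hydroxy aldehyde F8, and aldol addition of enolate 17 (one extra equivalent for the free hydroxyl) gives 19 directly.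

Further compounds

F1 | step 13 | (1R,3S,4E,6S,10R)-3-acetoxy-13-(tert-butyldimethylsilyloxy)-1,10-epoxygermacra-4,7(11)-dien-12,6-olide (C6 epimer of 26) | CC(C)(C)[Si](C)(C)OCC1=C2CC[C@@]3(C)O[C@@H]3C[C@H](OC(C)=O)/C(C)=C/[C@@H]2OC1=O
F2 | step 13 | ring-fused 2-(tert-butyldimethylsilyloxy)furan from F1 (furan atoms O, C6, C7, C11, C12; C13 silyl ether, C3 acetate, 1,10-epoxide and 4E alkene kept) | C1C[C@@]2(C)O[C@@H]2C[C@H](OC(C)=O)/C(C)=C/c2oc(O[Si](C)(C)C(C)(C)C)c(CO[Si](C)(C)C(C)(C)C)c21
F3 | step 10 | C6-deacetyl 7, (3R,7S,8E)-7,10-dihydroxy-3,8-dimethyl-3-(triethylsilyloxy)-... diol drawn by SMILES (free C3 and C6 hydroxyls, C1 ketone, C10 silyl ether) | CC(C)=CCC[C@@](C)(O[Si](CC)(CC)CC)C(=O)C[C@H](O)/C(C)=C/CO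
F4 | step 10 | C6 tert-butyldimethylsilyl ether of F3 (free C3 hydroxyl) | CC(C)=CCC[C@@](C)(O[Si](CC)(CC)CC)C(=O)C[C@H](O)/C(C)=C/CO[Si](C)(C)C(C)(C)C
F5 | step 10 | (1S,3S)-anti C3 acetate, C1 alcohol from F4 (C6 and C10 silyl ethers) | CC(C)=CCC[C@@](C)(O[Si](CC)(CC)CC)[C@@H](O)C[C@H](OC(C)=O)/C(C)=C/CO[Si](C)(C)C(C)(C)C
F6 | step 10 | C1 mesylate of F5 | CC(C)=CCC[C@@](C)(O[Si](CC)(CC)CC)[C@@H](OS(C)(=O)=O)C[C@H](OC(C)=O)/C(C)=C/CO[Si](C)(C)C(C)(C)C
F7 | step 10 | (2S,3E)-5-hydroxy-3-methyl-1-[(2R,3R)-3-methyl-3-(4-methylpent-3-en-1-yl)oxiran-2-yl]pent-3-en-2-yl acetate (C6-deacetyl 12) | CC(C)=CCC[C@@]1(C)O[C@@H]1C[C@H](OC(C)=O)/C(C)=C/CO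
F8 | step 10 | (2S,3E)-5-hydroxy-3-methyl-1-[(2R,3R)-3-methyl-3-(3-oxopropyl)oxiran-2-yl]pent-3-en-2-yl acetate (C6-deacetyl 14) | O=CCC[C@@]1(C)O[C@@H]1C[C@H](OC(C)=O)/C(C)=C/CO
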